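The data were computed for an exercise; scatter was added.

The incoming ligand is the limiting reagent of blue: each complex can take two exchanges, and blue is charged with 0.800 equiv. So keep a ledger of that ligand.

common to all: starting complex 0.20 M

| run | incoming ligand | remark | time |
|---|---|---|---|
| south-west | 1.1 equiv | run made earlier |  |
| north | 6.2 equiv | run made earlier |  |
| ochre | 4.00 equiv |  | 20 min |
| violet | 1.00 equiv |  | 20 min |
| blue | 0.800 equiv |  | 20 min |

- south-west (time / min: complex with one exchanged / %, complex with two exchanged / %, starting complex / %): 1.00: 6.6, 0.5, 93.1; 3.00: 12.2, 1.9, 85.0; 6.00: 19.5, 3.0, 75.5; 8.00: 21.4, 4.7, 71.1; 12.0: 25.1, 6.8, 62.2; 15.0: 25.9, 9.8, 58.4; 20.0: 26.5, 11.2, 52.2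
- north (time / min: complex with one exchanged / %, complex with two exchanged / %, starting complex / %): 1.00: 22.7, 8.7, 67.9; 3.00: 26.3, 23.5, 40.7; 6.00: 17.3, 35.5, 19.3; 8.00: 12.5, 39.4, 13.2; 12.0: 5.5, 44.2, 5.8; 15.0: 3.2, 44.7, 2.9; 20.0: 1.5, 47.1, 1.3

(scatter of a reading: 0.5 percentage points)



- which of these holds the largest part of the starting complex at the end of ochre (starting complex / complex with one exchanged / complex with two exchanged)
- which of these holds the largest part of the starting complex at the end of violet (starting complex / complex with one exchanged / complex with two exchanged)
- which of these holds the largest part of the starting complex at the end of blue (starting complex / complex with one exchanged / complex with two exchanged)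
- complex with one exchanged at the end of blue, in percent of the starting complex charged

At 20.0 min the three readings of south-west sum to 89.9% of the charge, so I count every complex that has left the start and is not singly exchanged as doubly exchanged. South-west has then spent 69.1% of the complex charged by 20.0 min. I assume blue, at the same concentration of complex, spends the same share of its ligand, which makes 50.3% of the complex charged. South-west had spent 50.5% at 12.0 min, with 62.2% of starting complex left, so I take that for blue's end.

How is that spending divided? If both steps are first order in the same free ligand, the ligand cancels from the ratio of their rates, leaving the two amounts of complex and one number: the selectivity factor, the second step's rate constant over the first's. At the peak of the complex with one exchanged, it equals starting complex over that complex. South-west's highest reading of it, at 20.0 min, gives 1.97, and north's highest, at 3.00 min, gives 1.55. Neither reading need be the peak itself. Their geometric mean, my reading of the factor κ, is 1.75. With s the fraction of starting complex left, the complex with one exchanged is (s − s^κ)/(κ − 1). For blue that is 24.9%. The remaining 25.4% of spent ligand makes 12.7% of doubly exchanged complex, counted as above, and the books close with 62.4% of starting complex.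

The forecast names complex with two exchanged for ochre, starting complex for violet and starting complex for blue, and gives 25.5% (23.5% to 27.5%) for the complex with one exchanged, somewhat above my figure, adding “The starting complex remains largest.”

Blue gives 24.4% of the complex with one exchanged, beside 62.2% of starting complex, and ochre and violet end as complex with two exchanged and starting complex. By the factor, an estimate, blue at 20 min makes this complex 1.46 times as fast as it uses it, and at 200 min blue stands at 26.4%.

    starting complex + incoming ligand → leaving ligand + complex with one exchanged (k = 0.469 /M/min)
    complex with one exchanged + incoming ligand → leaving ligand + complex with two exchanged (k = 0.855 /M/min)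
    incoming ligand ⇌ dormant form (K = 0.990, k = 1.14 /min)
    complex with two exchanged ⇌ isomer of the product (K = 1.12, k = 0.407 /min)

One more flask, like blue but with 3.20 equiv of incoming ligand, ends with 12.9% of starting complex. The factor then gives 13.5% of the complex with one exchanged, and the flask gives 12.8%.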